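**Strategy.** Ring C of the upper flavan unit (O1, C2, C3, C4, C4a, C8a) is reached by ring expansion. A 2-aryl-3-hydroxy-2,3-dihydrobenzofuran-3-carbaldehyde, whose five-membered ring holds O1, C2, C4, C4a and C8a and carries C3 as a formyl group, rearranges as its alkoxide by an α-ketol 1,2-shift of C2 from C4 to C3. This single operation makes the six-membered ring, relays chirality to C3 and unveils the C4 ketone, exploiting the C3-hydroxy/benzylic C4 pattern of ring C. The ketone then provides both the C4 electrophile and, after deoxygenation, the lower unit; a Friedel–Crafts coupling of two C6-brominated halves forms the 4→8 bond.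

Key step: step 5

Remark: 6-hydroxy-1-benzofuran-2(3H)-one (the lactone of 2,4-dihydroxyphenylacetic acid) is taken as a purchasable building block; flavan numbering (O1, C2, C3, C4, C4a, C8a) is used for the atoms of the upper ring C in all intermediates.

Step 1
Reactants: 1 6-hydroxy-1-benzofuran-2(3H)-one; 2 3,4-bis(benzyloxy)benzaldehyde
Product: 3 (3E)-3-[3,4-bis(benzyloxy)benzylidene]-6-hydroxy-1-benzofuran-2(3H)-one
Conditions: Et3N (0.2 equiv), 4 Å MS, toluene, 80 °C
Reagents that add atoms: none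
Why: Knoevenagel condensation of the acidic lactone CH2 with the aryl aldehyde; the (E)-benzylidene lactone (aryl anti to the lactone carbonyl, cis to ring A) is expected as the thermodynamic isomer and should be purified by crystallisation.

Step 2
Reactants: 3 (3E)-3-[3,4-bis(benzyloxy)benzylidene]-6-hydroxy-1-benzofuran-2(3H)-one
Product: 4 (3E)-6-(benzyloxy)-3-[3,4-bis(benzyloxy)benzylidene]-1-benzofuran-2(3H)-one
Conditions: BnBr (1.2 equiv), K2CO3, DMF, 0 °C to rt
Reagents that add atoms: benzyl bromide, BrCc1ccccc1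
Why: Williamson etherification of the only free phenol; it is placed after the condensation because no acidic lactone C–H remains, so C-benzylation cannot compete.

Step 3
Reactants: 4 (3E)-6-(benzyloxy)-3-[3,4-bis(benzyloxy)benzylidene]-1-benzofuran-2(3H)-one
Product: 5 (3R,3'S)-6-(benzyloxy)-3'-[3,4-bis(benzyloxy)phenyl]-2H-spiro[1-benzofuran-3,2'-oxiran]-2-one
Conditions: ent-Shi diacetate ketone (L-fructose series, 30 mol%), KHSO5 (as Oxone, 2KHSO5·KHSO4·K2SO4), NaHCO3, Bu4NHSO4 (cat.), MeCN/H2O, 0 °C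
Reagents that add atoms: potassium peroxymonosulfate, [K+].OOS(=O)(=O)[O-]
Why: Shi asymmetric epoxidation by a chiral dioxirane; concerted syn oxygen transfer keeps the two aryl groups cis on the oxirane, and the L-series ketone is chosen by the spiro transition-state model to make the benzylic carbon S and the spiro carbon R, the lactone carbonyl on the spiro carbon keeping the electron-rich epoxide stable.

Step 4
Reactants: 5 (3R,3'S)-6-(benzyloxy)-3'-[3,4-bis(benzyloxy)phenyl]-2H-spiro[1-benzofuran-3,2'-oxiran]-2-one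
Product: 7 (2R,3R)-6-(benzyloxy)-2-[3,4-bis(benzyloxy)phenyl]-3-hydroxy-2,3-dihydro-1-benzofuran-3-carbaldehyde, via spiro-epoxy lactol 6 (not isolated)
Conditions: i-Bu2AlH (1.1 equiv), CH2Cl2, −78 °C; then AcOH (5 equiv), −78 to 0 °C
Reagents that add atoms: none
Why: Half-reduction of the aryl lactone gives the lactol, whose ring-chain tautomer is an o-hydroxyaryl epoxy aldehyde; under mild acid the phenol opens the epoxide at the p-alkoxybenzylic carbon with inversion (epoxide-opening cyclisation, the formyl group disfavouring ionisation at the other oxirane carbon), which sets C2 as R and places the aryl group cis to the new tertiary hydroxyl.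

Step 5
Reactants: 7 (2R,3R)-6-(benzyloxy)-2-[3,4-bis(benzyloxy)phenyl]-3-hydroxy-2,3-dihydro-1-benzofuran-3-carbaldehyde
Product: 8 (2R,3R)-7-(benzyloxy)-2-[3,4-bis(benzyloxy)phenyl]-3-hydroxy-2,3-dihydro-4H-chromen-4-one
Conditions: KN(SiMe3)2 (1.05 equiv), 18-crown-6 (1.1 equiv), THF, −78 to −30 °C; AcOH, −78 °C
Reagents that add atoms: none
Why: The crown-ether-separated potassium alkoxide at C4 pushes the C4–C2 bond onto the neighbouring formyl carbon C3 while C4 becomes the ketone, an α-ketol (acyloin) rearrangement. The closest known reaction type is the base-induced ring expansion of 1-hydroxycycloalkanecarbaldehydes and 1-acylcycloalkanols (as in the D-homoannulation of 17-hydroxy-20-oxo steroids). Ring C (O1–C2–C3–C4–C4a–C8a) is closed by a suprafacial 1,2-shift that inserts C3 into the five-membered O1–C2–C4–C4a–C8a ring, a ring expansion by one atom and not a cyclisation. C2 migrates with retention, and C3 is controlled by the quaternary carbinol centre: in the non-chelated alkoxide the two oxygens are antiperiplanar, C2 attacks the formyl face on its own side, and the (2R,3R)-aldehyde (aryl cis to O−) should give the 2,3-trans (2R,3R) ketol. The step needs migration of the sp3 carbon C2 and not of the aryl carbon C4a; the anionic manifold favours the benzylic, α-oxygenated C2 over the electron-rich aryl group, and any aryl-shift isomer (4-hydroxyflavan-3-one) is funnelled to the same conjugated ketol by enediol tautomerism. The driving force is the change from aldehyde and tertiary alkoxide to aryl ketone and secondary alkoxide in a strain-free six-membered ring.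

Step 6
Reactants: 8 (2R,3R)-7-(benzyloxy)-2-[3,4-bis(benzyloxy)phenyl]-3-hydroxy-2,3-dihydro-4H-chromen-4-one
Product: 9 (2R,3S,4R)-7-(benzyloxy)-2-[3,4-bis(benzyloxy)phenyl]-3,4-dihydro-2H-chromene-3,4-diol
Conditions: NaBH4, THF/MeOH, −20 to 0 °C
Reagents that add atoms: none
Why: Borohydride reduction of the 2,3-trans dihydroflavonol should give mainly the 3,4-trans diol; the C4 configuration is not critical because C4 is ionised in steps 8 and 9.

Step 7
Reactants: 9 (2R,3S,4R)-7-(benzyloxy)-2-[3,4-bis(benzyloxy)phenyl]-3,4-dihydro-2H-chromene-3,4-diol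
Product: 10 (2R,3S,4R)-7-(benzyloxy)-2-[3,4-bis(benzyloxy)phenyl]-6-bromo-3,4-dihydro-2H-chromene-3,4-diol
Conditions: N-bromosuccinimide (1.05 equiv), CH2Cl2, −40 to 0 °C
Reagents that add atoms: N-bromosuccinimide, O=C1CCC(=O)N1Br
Why: Electrophilic aromatic bromination at C6 of ring A (para to O1, ortho to the 7-benzyloxy group, less hindered than C8 and far more activated than ring B); the bromine blocks C6 in both halves and is removed in the last step.

Step 8
Reactants: 10 (2R,3S,4R)-7-(benzyloxy)-2-[3,4-bis(benzyloxy)phenyl]-6-bromo-3,4-dihydro-2H-chromene-3,4-diol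
Product: 11 (2R,3S)-7-(benzyloxy)-2-[3,4-bis(benzyloxy)phenyl]-6-bromo-3,4-dihydro-2H-chromen-3-ol
Conditions: Et3SiH (3 equiv), CF3CO2H (5 equiv), CH2Cl2, −20 °C
Reagents that add atoms: none
Why: Ionic hydrogenation: the C4 hydroxyl ionises to the 7-alkoxy-stabilised benzylic cation, which the silane reduces; C2 and C3 are untouched, giving the protected lower (fisetinidol) unit.

Step 9
Reactants: 10 (2R,3S,4R)-7-(benzyloxy)-2-[3,4-bis(benzyloxy)phenyl]-6-bromo-3,4-dihydro-2H-chromene-3,4-diol; 11 (2R,3S)-7-(benzyloxy)-2-[3,4-bis(benzyloxy)phenyl]-6-bromo-3,4-dihydro-2H-chromen-3-ol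
Product: 12 (2R,3S,4S)-7-(benzyloxy)-4-[(2R,3S)-7-(benzyloxy)-2-[3,4-bis(benzyloxy)phenyl]-6-bromo-3-hydroxy-3,4-dihydro-2H-chromen-8-yl]-2-[3,4-bis(benzyloxy)phenyl]-6-bromo-3,4-dihydro-2H-chromen-3-ol
Conditions: Yb(OTf)3 (10 mol%), 11 (3 equiv), 4 Å MS, CH2Cl2, 0 °C to rt
Reagents that add atoms: none
Why: Lewis-acid ionisation of the C4 hydroxyl gives the benzylic cation, which is attacked in a Friedel–Crafts alkylation by C8 of 11 (C6 blocked by bromine) on the face anti to the C3 hydroxyl, so the new C4 centre should be 3,4-trans (4S); the excess of 11 suppresses self-condensation.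

Step 10
Reactants: 12 (2R,3S,4S)-7-(benzyloxy)-4-[(2R,3S)-7-(benzyloxy)-2-[3,4-bis(benzyloxy)phenyl]-6-bromo-3-hydroxy-3,4-dihydro-2H-chromen-8-yl]-2-[3,4-bis(benzyloxy)phenyl]-6-bromo-3,4-dihydro-2H-chromen-3-ol
Product: 13 (2R,3S,4S)-2-(3,4-dihydroxyphenyl)-4-[(2R,3S)-2-(3,4-dihydroxyphenyl)-3,7-dihydroxy-3,4-dihydro-2H-chromen-8-yl]-3,4-dihydro-2H-chromene-3,7-diol (CNP0189433.1)
Conditions: H2 (1 atm), Pd(OH)2/C, Et3N (2.5 equiv), THF/MeOH/H2O, rt
Reagents that add atoms: none
Why: Catalytic hydrogenolysis cleaves the six benzyl ethers and both aryl C–Br bonds without touching the five stereocentres.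

**Compound list**

1 | 6-hydroxy-1-benzofuran-2(3H)-one | O=C1Cc2ccc(O)cc2O1 | starting material
2 | 3,4-bis(benzyloxy)benzaldehyde | O=Cc1ccc(OCc2ccccc2)c(OCc2ccccc2)c1 | starting material
3 | (3E)-3-[3,4-bis(benzyloxy)benzylidene]-6-hydroxy-1-benzofuran-2(3H)-one | O=C1Oc2cc(O)ccc2/C1=C\c1ccc(OCc2ccccc2)c(OCc2ccccc2)c1 | intermediate
4 | (3E)-6-(benzyloxy)-3-[3,4-bis(benzyloxy)benzylidene]-1-benzofuran-2(3H)-one | O=C1Oc2cc(OCc3ccccc3)ccc2/C1=C\c1ccc(OCc2ccccc2)c(OCc2ccccc2)c1 | intermediate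
5 | (3R,3'S)-6-(benzyloxy)-3'-[3,4-bis(benzyloxy)phenyl]-2H-spiro[1-benzofuran-3,2'-oxiran]-2-one | O=C1Oc2cc(OCc4ccccc4)ccc2[C@]13O[C@H]3c1ccc(OCc2ccccc2)c(OCc2ccccc2)c1 | intermediate
6 | (3R,3'S)-6-(benzyloxy)-3'-[3,4-bis(benzyloxy)phenyl]-2H-spiro[1-benzofuran-3,2'-oxiran]-2-ol (both lactol epimers) | OC1Oc2cc(OCc4ccccc4)ccc2[C@]13O[C@H]3c1ccc(OCc2ccccc2)c(OCc2ccccc2)c1 | intermediate (not isolated)
7 | (2R,3R)-6-(benzyloxy)-2-[3,4-bis(benzyloxy)phenyl]-3-hydroxy-2,3-dihydro-1-benzofuran-3-carbaldehyde | O=C[C@]1(O)[C@@H](c3ccc(OCc4ccccc4)c(OCc4ccccc4)c3)Oc2cc(OCc3ccccc3)ccc21 | intermediate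
8 | (2R,3R)-7-(benzyloxy)-2-[3,4-bis(benzyloxy)phenyl]-3-hydroxy-2,3-dihydro-4H-chromen-4-one | O=C1c2ccc(OCc3ccccc3)cc2O[C@H](c2ccc(OCc3ccccc3)c(OCc3ccccc3)c2)[C@H]1O | intermediate
9 | (2R,3S,4R)-7-(benzyloxy)-2-[3,4-bis(benzyloxy)phenyl]-3,4-dihydro-2H-chromene-3,4-diol | c1ccccc1COc1ccc2c(c1)O[C@H](c1ccc(OCc3ccccc3)c(OCc3ccccc3)c1)[C@@H](O)[C@@H]2O | intermediate
10 | (2R,3S,4R)-7-(benzyloxy)-2-[3,4-bis(benzyloxy)phenyl]-6-bromo-3,4-dihydro-2H-chromene-3,4-diol | c1ccccc1COc1c(Br)cc2c(c1)O[C@H](c1ccc(OCc3ccccc3)c(OCc3ccccc3)c1)[C@@H](O)[C@@H]2O | intermediate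
11 | (2R,3S)-7-(benzyloxy)-2-[3,4-bis(benzyloxy)phenyl]-6-bromo-3,4-dihydro-2H-chromen-3-ol | c1ccccc1COc1c(Br)cc2c(c1)O[C@H](c1ccc(OCc3ccccc3)c(OCc3ccccc3)c1)[C@@H](O)C2 | intermediate
12 | (2R,3S,4S)-7-(benzyloxy)-4-[(2R,3S)-7-(benzyloxy)-2-[3,4-bis(benzyloxy)phenyl]-6-bromo-3-hydroxy-3,4-dihydro-2H-chromen-8-yl]-2-[3,4-bis(benzyloxy)phenyl]-6-bromo-3,4-dihydro-2H-chromen-3-ol | c1ccccc1COc1c(Br)cc2c(c1)O[C@H](c1ccc(OCc3ccccc3)c(OCc3ccccc3)c1)[C@@H](O)[C@@H]2c1c(OCc3ccccc3)c(Br)cc2c1O[C@H](c1ccc(OCc3ccccc3)c(OCc3ccccc3)c1)[C@@H](O)C2 | intermediate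
13 | (2R,3S,4S)-2-(3,4-dihydroxyphenyl)-4-[(2R,3S)-2-(3,4-dihydroxyphenyl)-3,7-dihydroxy-3,4-dihydro-2H-chromen-8-yl]-3,4-dihydro-2H-chromene-3,7-diol | Oc1ccc2c(c1)O[C@H](c1ccc(O)c(O)c1)[C@@H](O)[C@@H]2c1c(O)ccc2c1O[C@H](c1ccc(O)c(O)c1)[C@@H](O)C2 | target

**Total step count:** 10. **Longest linear sequence:** 10 steps (1 → 3 → 4 → 5 → 7 → 8 → 9 → 10 → 11 → 12 → 13; compound 11 is made from 10 and coupled with a second portion of 10).

**Steps most likely to fail**

Step 4. The acid-promoted opening may run through an open benzylic cation, which would scramble C2 and later erode the enantiomeric purity of both halves. A 1,2-shift of the formyl group or over-reduction of the lactol could also divert material. The fallback sets out from 5 and returns at 7. The lactone of 5 would be reduced completely with LiBH4 (THF, 0 °C) to the phenolic epoxy alcohol [(2S,3S)-2-[4-(benzyloxy)-2-hydroxyphenyl]-3-[3,4-bis(benzyloxy)phenyl]oxiran-2-yl]methanol F1. Ti(OiPr)4 (1.2 equiv, CH2Cl2, 0 °C) would then bind the primary alkoxide and the epoxide oxygen and direct the phenol to the distal benzylic carbon with inversion, giving (2R,3S)-6-(benzyloxy)-2-[3,4-bis(benzyloxy)phenyl]-3-(hydroxymethyl)-2,3-dihydro-1-benzofuran-3-ol F2. Parikh–Doering oxidation (SO3·pyridine, DMSO, Et3N, 0 °C) of the primary alcohol would lead back to 7.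

Step 5. The aryl carbon C4a may migrate in competition with C2, and the resulting 3-ketone could enolise towards C2 and lose configuration. The product enolate could also expel the phenoxide (ring opening), or the alkoxide could revert to the epoxide before it rearranges. The fallback sets out from 7 and returns at 8, replacing the free alkoxide by a neutral silyl ether and a bulky Lewis acid. Silylation (Me3SiCl, imidazole, DMF) would give (2R,3R)-6-(benzyloxy)-2-[3,4-bis(benzyloxy)phenyl]-3-[(trimethylsilyl)oxy]-2,3-dihydro-1-benzofuran-3-carbaldehyde F3. Methylaluminium bis(4-bromo-2,6-di-tert-butylphenoxide), MeAl(OAr)2 (CH2Cl2, −78 to −20 °C), a known promoter for the rearrangement of α-silyloxy aldehydes to α-silyloxy ketones in the non-chelated geometry, should give (2R,3R)-7-(benzyloxy)-2-[3,4-bis(benzyloxy)phenyl]-3-[(trimethylsilyl)oxy]-2,3-dihydro-4H-chromen-4-one F4. HF·pyridine (THF, 0 °C) would then free the hydroxyl to give 8.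

Step 9. The cation from 10 may be captured by C8 of a second molecule of 10 or of the product (oligomerisation), by ring B of 11, or on the wrong face of C4. The fallback sets out from 10 and returns at 12, changing the donor and the mode of activation. Benzyl mercaptan in AcOH would convert 10 into the thioether (2R,3R,4R)-4-(benzylsulfanyl)-7-(benzyloxy)-2-[3,4-bis(benzyloxy)phenyl]-6-bromo-3,4-dihydro-2H-chromen-3-ol F5 (either C4 epimer serves). Thiophilic activation with AgBF4 (THF, −78 to 0 °C) in the presence of 11 releases the C4 cation slowly at low temperature and should give 12 with less self-condensation.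

**Further compounds**

F1 | step 4 | [(2S,3S)-2-[4-(benzyloxy)-2-hydroxyphenyl]-3-[3,4-bis(benzyloxy)phenyl]oxiran-2-yl]methanol | OC[C@]1(c2ccc(OCc3ccccc3)cc2O)O[C@H]1c1ccc(OCc2ccccc2)c(OCc2ccccc2)c1
F2 | step 4 | (2R,3S)-6-(benzyloxy)-2-[3,4-bis(benzyloxy)phenyl]-3-(hydroxymethyl)-2,3-dihydro-1-benzofuran-3-ol | OC[C@]1(O)[C@@H](c3ccc(OCc4ccccc4)c(OCc4ccccc4)c3)Oc2cc(OCc3ccccc3)ccc21
F3 | step 5 | (2R,3R)-6-(benzyloxy)-2-[3,4-bis(benzyloxy)phenyl]-3-[(trimethylsilyl)oxy]-2,3-dihydro-1-benzofuran-3-carbaldehyde | O=C[C@]1(O[Si](C)(C)C)[C@@H](c3ccc(OCc4ccccc4)c(OCc4ccccc4)c3)Oc2cc(OCc3ccccc3)ccc21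
F4 | step 5 | (2R,3R)-7-(benzyloxy)-2-[3,4-bis(benzyloxy)phenyl]-3-[(trimethylsilyl)oxy]-2,3-dihydro-4H-chromen-4-one | O=C1c2ccc(OCc3ccccc3)cc2O[C@H](c2ccc(OCc3ccccc3)c(OCc3ccccc3)c2)[C@H]1O[Si](C)(C)C
F5 | step 9 | (2R,3R,4R)-4-(benzylsulfanyl)-7-(benzyloxy)-2-[3,4-bis(benzyloxy)phenyl]-6-bromo-3,4-dihydro-2H-chromen-3-ol | c1ccccc1COc1c(Br)cc2c(c1)O[C@H](c1ccc(OCc3ccccc3)c(OCc3ccccc3)c1)[C@@H](O)[C@@H]2SCc1ccccc1
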